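## Structural features

Ocophyllal B (14) is a benzofuran in which a benzene ring A (C3a, C4 to C7, C7a) is fused along the C3a–C7a bond to a furan ring B (O1, C2, C3, C3a, C7a). C2 carries a 3,4,5-trimethoxyphenyl group (ring C) through a single aryl–heteroaryl bond. Ring B is fully substituted (aryl at C2, methyl at C3), and ring A carries a methoxy group at C7, next to the ring oxygen, and a formyl group at C5, para to O1. The target has no stereocentre; the only stereocentres of the plan are C2 and C3 of a 2,3-dihydro intermediate, which stand next to each other and are both erased at the end. The fragile groups are the aldehyde (towards hydride and carbon nucleophiles such as ylides), the electron-rich arenes (towards electrophiles and oxidants) and, once the aldehyde is masked, an acid-labile acetal whose C–H is also hydridic. The real difficulty is regiochemical: a 1,2,3,5-tetrasubstituted ring A must be joined to a furan in which aryl and methyl sit on defined carbons, without 3-aryl-2-methyl isomers. The key step exploits C2 of ring B, a benzylic carbon bonded only to O1, C3 and ring C. It can arrive as the single carbon of a sulfonium ylide that first attacks C3 as a nucleophile and is then attacked by O1 as an electrophile. The remaining atoms (O1, C7a, C3a, C3 and the C3 methyl) map onto an ortho-quinone methide, and hence onto an ortho-hydroxyacetophenone.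

## Logic of the disconnections

14 to 13. The C2=C3 double bond of 14 is taken back to the C2–H/C3–H single bond of 13; no skeletal bond is cut. The reason is to make C2 and C3 saturated so that ring B can be assembled by polar bond formation at sp3 carbons. The gain is access to a two-fragment annulation; the cost is two transient stereocentres that need no control. The forward step must abstract hydride from C2 without over-oxidising rings A and C. The formyl group is therefore set free before this step, because the masked form in 12 carries a second, strongly hydridic C–H that a quinone oxidant would also attack.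

13 to 12. The C=O of 13 is exchanged for the two C–O bonds of the cyclic acetal in 12. The annulation uses a carbon nucleophile that would also add to an aldehyde, and the masked ring A is more electron-rich, which helps the elimination that opens the annulation. The forward hydrolysis must be mild enough to leave the benzylic C2–O1 bond untouched.

12 to 6 and 9 (through 10 and 11). Ring B is opened at O1–C2 and C2–C3. C2 leaves with ring C as the benzylic carbon of 9, and O1, C7a, C3a, C3 and the methyl stay in 6. The cut follows the natural polarity of C2 (donor towards C3, acceptor towards O1). The gain is large: one ring, two bonds and the ring B–ring C connection arise from two fragments of similar size, and the carbon bearing ring C can only end up between O1 and C3. The forward step demands that 10 be released under conditions where 11 exists, that 10 be trapped faster than it tautomerises, and that no carbonyl electrophile compete.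

9 to 7 and 8. The S–C(benzyl) bond is cut. This reduces 9 to two commercial compounds and needs only a clean SN2 alkylation whose product crystallises.

6 to 4 and 5. The C–S bond at the future C3 is cut. The sulfone is chosen as the quinone methide precursor because it should be crystalline, stable to storage and acid, and ionise only from the phenoxide. The forward substitution runs under acid, which threatens the acetal. It is therefore designed without added water and with no acid stronger than the sulfinic acid itself.

4 to 3. The carbinol C–H bond is removed, returning the benzylic alcohol to the aryl ketone. The forward hydride reduction needs the aldehyde to be masked already and a work-up that is not acidic.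

3 to 2. The acetal C–O bonds are removed. This leaves a keto-aldehyde and asks the forward step to differentiate aldehyde from ketone, which the deactivated, hydrogen-bonded ortho-hydroxyaryl ketone makes possible.

2 to 1. The C5–CHO bond is cut. Ring A of 1 already holds the hydroxyl, the methoxy group and the two-carbon unit that becomes C3 and its methyl. The forward electrophilic formylation must go para to the hydroxyl, the only position on which all directing effects agree.

## Other disconnections considered

Alternative 1: The cut is C5=C6 of ring A, with rings B and C already in place. The precursor would be the tetrasubstituted furan A2, 1-[3-[2-({[tert-butyl(dimethyl)silyl]oxy}methyl)prop-2-en-1-yl]-4-methyl-5-(3,4,5-trimethoxyphenyl)furan-2-yl]prop-2-en-1-one. Ring-closing metathesis with (H2IMes)(PCy3)Cl2Ru=CHPh, the second-generation Grubbs catalyst, would join the acryloyl alkene and the 1,1-disubstituted allyl alkene. The resulting bicyclic dienone should tautomerise to the phenol A1, 5-({[tert-butyl(dimethyl)silyl]oxy}methyl)-3-methyl-2-(3,4,5-trimethoxyphenyl)-1-benzofuran-7-ol.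
- In favour: the closure is driven by aromatisation, the pairing of an electron-poor enone alkene with a 1,1-disubstituted alkene suits this catalyst, the regiochemistry of ring A cannot be wrong, and the conditions are neutral.
- Against: A2 is a furan with four different substituents and would need a long preparation, the vinyl ketone is prone to polymerisation and conjugate addition, and A1 still needs O-methylation, desilylation and oxidation of the primary alcohol.
- Comparison: the mechanism is as well understood as that of the chosen annulation. It is the better plan on two points: no stereocentre is ever made and no oxidative aromatisation is needed, and the free C7 phenol of A1 allows late variation of that ether. It is weaker on step economy, on the oxidation level of the C5 carbon, and because the hard part (the furan) is moved into the precursor instead of being solved by the key step.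

Alternative 2: The cuts are C4–C5 and C6–C7, so ring A is built onto the furoate A4, methyl 3,4-dimethyl-5-(3,4,5-trimethoxyphenyl)furan-2-carboxylate. LiN(i-Pr)2 would deprotonate the methyl group vinylogous to the ester. The anion would add to the vinyl sulfoxide A5, [(1E)-3,3-diethoxyprop-1-ene-1-sulfinyl]benzene, and the sulfinyl carbanion would close onto the ester. Thermal loss of the sulfenic acid and tautomerisation would give A3, 5-(diethoxymethyl)-3-methyl-2-(3,4,5-trimethoxyphenyl)-1-benzofuran-7-ol.
- In favour: two C–C bonds and the aromatisation occur in one flask, C5 arrives at the aldehyde oxidation level as a base-stable acetal, and the C7 oxygen comes from the ester.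
- Against: A4 needs its own multistep synthesis, the lateral deprotonation must distinguish two methyl groups, the β-substituted acceptor A5 carries a bulky acetal and should be sluggish, and the step needs a strong base at low temperature.
- Comparison: the end-game (O-methylation, mild acid hydrolysis) is two steps, equal to the chosen plan, and it is better in that no oxidant is required and the acetal never meets acid before its removal. The chosen plan is stronger before the key step, where it starts from a cheap trisubstituted benzene and builds the fully substituted furan in the key step itself. It is also safer in reagents.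

Alternative 3: The cut is C7–C7a, preceded by the C4=C5 bond of a Stobbe condensation. The furaldehyde A8, 4-methyl-5-(3,4,5-trimethoxyphenyl)furan-3-carbaldehyde, would be condensed with a succinate diester to the half-ester A7, (3E)-3-(methoxycarbonyl)-4-[4-methyl-5-(3,4,5-trimethoxyphenyl)furan-3-yl]but-3-enoic acid. Ac2O and NaOAc would activate the acid, and intramolecular acylation at the free α position of the furan, enolisation and acetylation would give A6, methyl 7-acetoxy-3-methyl-2-(3,4,5-trimethoxyphenyl)-1-benzofuran-5-carboxylate.
- In favour: the reagents are cheap and the method is classical and scalable, with no transition metal and no cryogenic step. The only free and most nucleophilic furan position is the one that must react.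
- Against: the furan must survive hot Ac2O, only the E half-ester can cyclise, C5 arrives as an ester and C7 as an acetate, so deacetylation, methylation, reduction and reoxidation follow, and A8 is not a simple starting material.
- Comparison: the key step is the equal or the better of the chosen one in robustness and cost, and no aldehyde protecting group and no stereochemical issue arise. It is weaker on redox and step economy after the key step and on the length of the route to the furan.

Key step: step 6

## Route

Remark on the chemistry: 4, 6, 12 and 13 are racemates. For 12 and 13 one enantiomer of the trans pair is written; any cis component would serve equally, because step 8 removes both centres.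

Step 1
Reactants: 1 1-(2-hydroxy-3-methoxyphenyl)ethan-1-one (2'-hydroxy-3'-methoxyacetophenone)
Product: 2 3-acetyl-4-hydroxy-5-methoxybenzaldehyde
Conditions: hexamethylenetetramine (2 equiv), CF3CO2H, 85 °C; then H2O, 60 °C
Reagents that add atoms: hexamethylenetetramine C1N2CN3CN1CN(C2)C3; water O
Why: Duff formylation (aminomethylation by the iminium ion from hexamethylenetetramine, hydride transfer to a second iminium ion, hydrolysis). Both ortho positions of the phenol are occupied and the acetyl group directs meta, so all directing effects converge on the position para to the hydroxyl.

Step 2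
Reactants: 2 3-acetyl-4-hydroxy-5-methoxybenzaldehyde
Product: 3 1-[5-(1,3-dioxolan-2-yl)-2-hydroxy-3-methoxyphenyl]ethan-1-one
Conditions: HOCH2CH2OH (1.5 equiv), pyridinium p-toluenesulfonate (cat.), PhMe, reflux, Dean–Stark
Reagents that add atoms: ethylene glycol OCCO
Why: Acid-catalysed acetalisation with azeotropic removal of water. The aldehyde should react far faster than the methyl ketone, which is hindered, conjugated and hydrogen-bonded to the ortho hydroxyl, so a small excess of diol should give the mono-dioxolane.

Step 3
Reactants: 3 1-[5-(1,3-dioxolan-2-yl)-2-hydroxy-3-methoxyphenyl]ethan-1-one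
Product: 4 rac-4-(1,3-dioxolan-2-yl)-2-(1-hydroxyethyl)-6-methoxyphenol
Conditions: NaBH4, MeOH, 0 °C to rt; aq NH4Cl
Reagents that add atoms: none
Why: Borohydride reduction of the aryl ketone; the acetal is inert to hydride and the near-neutral work-up spares it. The carbinol centre forms as a racemate and is destroyed at the quinone methide stage.

Step 4
Reactants: 4 rac-4-(1,3-dioxolan-2-yl)-2-(1-hydroxyethyl)-6-methoxyphenol; 5 sodium p-toluenesulfinate
Product: 6 rac-4-(1,3-dioxolan-2-yl)-2-methoxy-6-[1-(4-methylbenzenesulfonyl)ethyl]phenol
Conditions: 5 (3 equiv), CF3CO2H (1.2 equiv), 4 Å molecular sieves, CH2Cl2, 0 °C to rt; aq NaHCO3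
Reagents that add atoms: none
Why: Acid-mediated SN1-type substitution: the ortho-hydroxybenzylic alcohol ionises to a protonated ortho-quinone methide, which the sulfinate captures at sulfur to give the sulfone as the thermodynamic product. The excess sulfinate levels the acid to p-toluenesulfinic acid and the sieves hold the water released, so the dioxolane should survive. The new stereocentre is uncontrolled and is lost in step 6.

Step 5
Reactants: 7 5-(bromomethyl)-1,2,3-trimethoxybenzene; 8 dimethyl sulfide
Product: 9 dimethyl(3,4,5-trimethoxybenzyl)sulfonium bromide
Conditions: 8 (3 equiv), acetone, rt, closed vessel; filtration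
Reagents that add atoms: none
Why: SN2 S-alkylation of the sulfide by a reactive benzylic bromide; the salt should crystallise from acetone, which drives the reaction and avoids chromatography. The closed vessel and a bleach scrubber contain the volatile, malodorous sulfide.

Step 6
Reactants: 6 rac-4-(1,3-dioxolan-2-yl)-2-methoxy-6-[1-(4-methylbenzenesulfonyl)ethyl]phenol; 9 dimethyl(3,4,5-trimethoxybenzyl)sulfonium bromide
Product: 12 rac-(2R,3R)-2-[7-methoxy-3-methyl-2-(3,4,5-trimethoxyphenyl)-2,3-dihydro-1-benzofuran-5-yl]-1,3-dioxolane (trans), via ortho-quinone methide 10 (not isolated), via sulfonium ylide 11 (not isolated)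
Conditions: 9 (1.5 equiv), Cs2CO3 (3 equiv), MeCN, 0 °C; slow addition of 6; rt
Reagents that add atoms: none
Why: Cs2CO3 deprotonates the phenol of 6, whose phenoxide expels p-toluenesulfinate (E1cB) to give 10, and the same base deprotonates 9 at its benzylic carbon to give the semi-stabilised ylide 11. The ylide carbon adds to the exocyclic methide carbon of 10 (the future C3, already carrying the methyl), a conjugate addition that restores the aromaticity of ring A and forms C2–C3. The phenoxide–sulfonium zwitterion then closes ring B by a 5-exo-tet SN2 displacement of dimethyl sulfide at the benzylic carbon, forming O1–C2. The closest known reaction type is the formal (4+1) annulation of ortho-quinone methides generated in situ with sulfur ylides to 2,3-dihydrobenzofurans. C2 and C3 are new stereocentres: their relative configuration is set in the backside displacement, where the zwitterion with aryl and methyl anti should close faster while the addition remains reversible, so the trans isomer is expected; there is no absolute control, and step 8 removes both centres. The step needs the ylide to choose the quinone methide over any carbonyl group, which the dioxolane secures, and the quinone methide to meet the ylide before it tautomerises to a vinylphenol, which the excess of 11 and the slow addition of 6 favour.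

Step 7
Reactants: 12 rac-(2R,3R)-2-[7-methoxy-3-methyl-2-(3,4,5-trimethoxyphenyl)-2,3-dihydro-1-benzofuran-5-yl]-1,3-dioxolane
Product: 13 rac-(2R,3R)-7-methoxy-3-methyl-2-(3,4,5-trimethoxyphenyl)-2,3-dihydro-1-benzofuran-5-carbaldehyde
Conditions: 1 M HCl aq, THF, rt
Reagents that add atoms: water O
Why: Acid-catalysed acetal hydrolysis; the dioxolane of a para-alkoxybenzaldehyde ionises easily, so dilute acid at room temperature should suffice without ionising the benzylic C2–O1 bond. Epimerisation at C2, should it occur, is without consequence.

Step 8
Reactants: 13 rac-(2R,3R)-7-methoxy-3-methyl-2-(3,4,5-trimethoxyphenyl)-2,3-dihydro-1-benzofuran-5-carbaldehyde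
Product: 14 7-methoxy-3-methyl-2-(3,4,5-trimethoxyphenyl)-1-benzofuran-5-carbaldehyde (ocophyllal B)
Conditions: DDQ (2,3-dichloro-5,6-dicyano-1,4-benzoquinone, 2 equiv), dry PhMe, 100 °C
Reagents that add atoms: none
Why: Quinone dehydrogenation: DDQ abstracts hydride from C2, which is benzylic to ring C and α to O1, and the oxocarbenium ion loses the C3 proton to give the aromatic furan, erasing both stereocentres. The aldehyde is inert to DDQ; the acetal was removed first because its hydridic C–H would otherwise be oxidised to an ester. The medium is kept dry because DDQ liberates HCN with water.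

## Compound list

1 | 1-(2-hydroxy-3-methoxyphenyl)ethan-1-one (2'-hydroxy-3'-methoxyacetophenone) | CC(=O)c1cccc(OC)c1O | starting material
2 | 3-acetyl-4-hydroxy-5-methoxybenzaldehyde | CC(=O)c1cc(C=O)cc(OC)c1O | intermediate
3 | 1-[5-(1,3-dioxolan-2-yl)-2-hydroxy-3-methoxyphenyl]ethan-1-one | CC(=O)c1cc(C2OCCO2)cc(OC)c1O | intermediate
4 | rac-4-(1,3-dioxolan-2-yl)-2-(1-hydroxyethyl)-6-methoxyphenol (racemic, one stereocentre) | CC(O)c1cc(C2OCCO2)cc(OC)c1O | intermediate
5 | sodium p-toluenesulfinate | Cc1ccc(S(=O)[O-])cc1.[Na+] | starting material
6 | rac-4-(1,3-dioxolan-2-yl)-2-methoxy-6-[1-(4-methylbenzenesulfonyl)ethyl]phenol (racemic, one stereocentre) | Cc1ccc(S(=O)(=O)C(C)c2cc(C3OCCO3)cc(OC)c2O)cc1 | intermediate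
7 | 5-(bromomethyl)-1,2,3-trimethoxybenzene | COc1cc(CBr)cc(OC)c1OC | starting material
8 | dimethyl sulfide | CSC | starting material
9 | dimethyl(3,4,5-trimethoxybenzyl)sulfonium bromide | C[S+](C)Cc1cc(OC)c(OC)c(OC)c1.[Br-] | intermediate
10 | (6E)-4-(1,3-dioxolan-2-yl)-6-ethylidene-2-methoxycyclohexa-2,4-dien-1-one (ortho-quinone methide; E geometry assumed, methyl turned away from the carbonyl group) | C/C=C1\C=C(C2OCCO2)C=C(OC)C1=O | intermediate (not isolated)
11 | dimethylsulfonium (3,4,5-trimethoxyphenyl)methanide (sulfonium ylide) | C[S+](C)[CH-]c1cc(OC)c(OC)c(OC)c1 | intermediate (not isolated)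
12 | rac-(2R,3R)-2-[7-methoxy-3-methyl-2-(3,4,5-trimethoxyphenyl)-2,3-dihydro-1-benzofuran-5-yl]-1,3-dioxolane (trans; one enantiomer written) | COc1cc([C@@H]2Oc3c(OC)cc(C4OCCO4)cc3[C@H]2C)cc(OC)c1OC | intermediate
13 | rac-(2R,3R)-7-methoxy-3-methyl-2-(3,4,5-trimethoxyphenyl)-2,3-dihydro-1-benzofuran-5-carbaldehyde (trans; one enantiomer written) | COc1cc([C@@H]2Oc3c(OC)cc(C=O)cc3[C@H]2C)cc(OC)c1OC | intermediate
14 | 7-methoxy-3-methyl-2-(3,4,5-trimethoxyphenyl)-1-benzofuran-5-carbaldehyde (ocophyllal B; no stereocentre) | COc1cc(-c2oc3c(OC)cc(C=O)cc3c2C)cc(OC)c1OC | target

## Step count and least certain steps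

Total step count: 8. Longest linear sequence: 7 steps (steps 1 to 4, then 6 to 8); step 5 is a one-step branch.

Step 6 (key step). Three processes may interfere:
- tautomerisation of the quinone methide to an ortho-vinylphenol by proton loss from the methyl group on its methide carbon;
- O-alkylation of the phenoxide by the sulfonium salt acting as a benzylating or methylating agent;
- slow deprotonation of the electron-rich benzylsulfonium salt by a carbonate base, which would leave the quinone methide to oligomerise.

Fallback: this abandons the ylide annulation and the dihydro level. It sets out from 3. O-acylation with 3,4,5-trimethoxybenzoyl chloride (Et3N, cat. 4-(dimethylamino)pyridine, CH2Cl2) would give 2-acetyl-4-(1,3-dioxolan-2-yl)-6-methoxyphenyl 3,4,5-trimethoxybenzoate F1. An intramolecular keto–ester McMurry coupling with low-valent titanium (TiCl4, Zn, pyridine, THF, reflux) would join the ketone carbon (C3) to the ester carbon (C2) and give 2-[7-methoxy-3-methyl-2-(3,4,5-trimethoxyphenyl)-1-benzofuran-5-yl]-1,3-dioxolane F2. Treatment with 1 M HCl in THF would then release the aldehyde, so the route is rejoined at 14 and steps 7 and 8 are not needed.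

Step 4. The likely failure is hydrolysis of the dioxolane by the sulfinic acid and the water that the substitution releases. The acetal carbon (para to the hydroxyl) and the carbinol carbon (ortho to it) are activated to a similar degree, so selectivity rests on the exclusion of water. Fallback: the acetal is sacrificed and reinstalled. From 4, the substitution is run with 5 in HCO2H/H2O at rt, where the acetal is hydrolysed on purpose, to give rac-4-hydroxy-3-methoxy-5-[1-(4-methylbenzenesulfonyl)ethyl]benzaldehyde F3. This is re-acetalised with ethylene glycol and catalytic pyridinium p-toluenesulfonate in PhMe under Dean–Stark conditions; the benzylic sulfone should tolerate weak acid, because sulfinate leaves only from the phenoxide. The route is rejoined at 6.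

Step 8. Hydride abstraction from C2 may be slow, because the formyl group para to O1 draws on the oxygen lone pair that stabilises the developing cation. Prolonged heating with a strong oxidant could then lead to oxidative degradation of the trimethoxyphenyl ring. Fallback: the formyl group is masked in a form that is neither a resonance acceptor nor a hydride donor. From 13, Ac2O with catalytic Sc(OTf)3 in MeCN would give the acylal rac-(2R,3R)-[7-methoxy-3-methyl-2-(3,4,5-trimethoxyphenyl)-2,3-dihydro-1-benzofuran-5-yl]methylene diacetate F4. DDQ in PhMe at 100 °C would dehydrogenate it to [7-methoxy-3-methyl-2-(3,4,5-trimethoxyphenyl)-1-benzofuran-5-yl]methylene diacetate F5. K2CO3 in MeOH at rt would cleave the acylal, and the route is rejoined at 14.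

## Further compounds

F1 | step 6 | 2-acetyl-4-(1,3-dioxolan-2-yl)-6-methoxyphenyl 3,4,5-trimethoxybenzoate | CC(=O)c1cc(C2OCCO2)cc(OC)c1OC(=O)c1cc(OC)c(OC)c(OC)c1
F2 | step 6 | 2-[7-methoxy-3-methyl-2-(3,4,5-trimethoxyphenyl)-1-benzofuran-5-yl]-1,3-dioxolane | COc1cc(-c2oc3c(OC)cc(C4OCCO4)cc3c2C)cc(OC)c1OC
F3 | step 4 | rac-4-hydroxy-3-methoxy-5-[1-(4-methylbenzenesulfonyl)ethyl]benzaldehyde | Cc1ccc(S(=O)(=O)C(C)c2cc(C=O)cc(OC)c2O)cc1
F4 | step 8 | rac-(2R,3R)-[7-methoxy-3-methyl-2-(3,4,5-trimethoxyphenyl)-2,3-dihydro-1-benzofuran-5-yl]methylene diacetate | COc1cc([C@@H]2Oc3c(OC)cc(C(OC(C)=O)OC(C)=O)cc3[C@H]2C)cc(OC)c1OC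
F5 | step 8 | [7-methoxy-3-methyl-2-(3,4,5-trimethoxyphenyl)-1-benzofuran-5-yl]methylene diacetate | COc1cc(-c2oc3c(OC)cc(C(OC(C)=O)OC(C)=O)cc3c2C)cc(OC)c1OC
A1 | alternative 1 | 5-({[tert-butyl(dimethyl)silyl]oxy}methyl)-3-methyl-2-(3,4,5-trimethoxyphenyl)-1-benzofuran-7-ol | CC(C)(C)[Si](C)(C)OCc1cc(O)c2oc(-c3cc(OC)c(OC)c(OC)c3)c(C)c2c1
A2 | alternative 1 | 1-[3-[2-({[tert-butyl(dimethyl)silyl]oxy}methyl)prop-2-en-1-yl]-4-methyl-5-(3,4,5-trimethoxyphenyl)furan-2-yl]prop-2-en-1-one | C=CC(=O)c1oc(-c2cc(OC)c(OC)c(OC)c2)c(C)c1CC(=C)CO[Si](C)(C)C(C)(C)C
A3 | alternative 2 | 5-(diethoxymethyl)-3-methyl-2-(3,4,5-trimethoxyphenyl)-1-benzofuran-7-ol | CCOC(OCC)c1cc(O)c2oc(-c3cc(OC)c(OC)c(OC)c3)c(C)c2c1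
A4 | alternative 2 | methyl 3,4-dimethyl-5-(3,4,5-trimethoxyphenyl)furan-2-carboxylate | COC(=O)c1oc(-c2cc(OC)c(OC)c(OC)c2)c(C)c1C
A5 | alternative 2 | [(1E)-3,3-diethoxyprop-1-ene-1-sulfinyl]benzene (racemic at sulfur) | CCOC(OCC)/C=C/S(=O)c1ccccc1
A6 | alternative 3 | methyl 7-acetoxy-3-methyl-2-(3,4,5-trimethoxyphenyl)-1-benzofuran-5-carboxylate | COC(=O)c1cc(OC(C)=O)c2oc(-c3cc(OC)c(OC)c(OC)c3)c(C)c2c1
A7 | alternative 3 | (3E)-3-(methoxycarbonyl)-4-[4-methyl-5-(3,4,5-trimethoxyphenyl)furan-3-yl]but-3-enoic acid | COC(=O)/C(CC(=O)O)=C/c1coc(-c2cc(OC)c(OC)c(OC)c2)c1C
A8 | alternative 3 | 4-methyl-5-(3,4,5-trimethoxyphenyl)furan-3-carbaldehyde | Cc1c(C=O)coc1-c1cc(OC)c(OC)c(OC)c1
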